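**Plan**
- Retrosynthesis opens the pyridine ring of the isoquinoline (C1, N2, C3, C4, C4a, C8a) at N–C1, N–C3, C4–C4a and C1–C8a. This ring is a 1,5-diketone plus ammonia, and the diketone is acetylacetone inserted into a C4a≡C8a aryne that the C8 methoxy group, sitting next to C8a, polarises.
- The aryne precursor (a 2-silylaryl triflate) is then cut at the biaryl bond C7–C1', and the naphthalene is cut back to an ortho-methallyl benzamide.
- Forward: naphthalene ring first (steps 1–2), O-methylation and bromination at C1' (steps 3–4), biaryl coupling (step 5), carbamate-directed silylation and triflation on the phenol ring (steps 6–8), pyridine ring last (step 9).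
- Stereochemistry: the target has no stereocentre; the hindered biaryl axis is not specified in the target and should arise as the racemate.

Key step: step 9

Assumption: N,N-diethyl-2-methoxybenzamide (1) and the phenol boronate 9 are taken as purchasable; isoquinoline numbering (C1–C8a) is used for the target and primed numbers for the naphthalene.

**Step 1**
Reactants: 1 N,N-diethyl-2-methoxybenzamide; 2 3-bromo-2-methylprop-1-ene (methallyl bromide)
Product: 5 N,N-diethyl-2-methoxy-6-(2-methylprop-2-en-1-yl)benzamide, via aryllithium 3 (not isolated), via arylmagnesium bromide 4 (not isolated)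
Conditions: s-BuLi, TMEDA, THF, −78 °C; MgBr2·OEt2, −78 to 0 °C; then 2, 0 °C to rt
Reagents that add atoms: none
Why: Directed ortho-metalation, in which the tertiary amide outranks the methoxy group so that H6 is removed, followed by transmetalation to the aryl Grignard reagent, which is allylated cleanly by methallyl bromide (direct and allylic displacement give the same product).

**Step 2**
Reactants: 5 N,N-diethyl-2-methoxy-6-(2-methylprop-2-en-1-yl)benzamide
Product: 6 8-methoxy-3-methylnaphthalen-1-ol
Conditions: MeLi (2.2 equiv), THF, −78 °C to rt; 1 M HCl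
Reagents that add atoms: none
Why: Anionic amide annulation of an ortho-allyl benzamide, in which MeLi removes a benzylic/allylic proton, the terminal carbon of the allyl anion attacks the amide carbonyl to close the six-membered ring, diethylamide leaves and the dienone tautomerises to the 1-naphthol.

**Step 3**
Reactants: 6 8-methoxy-3-methylnaphthalen-1-ol
Product: 7 1,8-dimethoxy-3-methylnaphthalene
Conditions: MeI, K2CO3, DMF, rt
Reagents that add atoms: iodomethane, CI
Why: Williamson O-methylation of the naphthoxide, with carbonate in DMF basic enough to overcome the peri hydrogen bond to the neighbouring methoxy group.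

**Step 4**
Reactants: 7 1,8-dimethoxy-3-methylnaphthalene
Product: 8 1-bromo-4,5-dimethoxy-2-methylnaphthalene
Conditions: NBS (1.0 equiv), MeCN, 0 °C, dark
Reagents that add atoms: N-bromosuccinimide, O=C1CCC(=O)N1Br
Why: Electrophilic aromatic bromination, expected at C4 of 7 because, of the two alpha positions para to a methoxy group, this one is also activated by the ortho methyl group (the preference that sends bromine to C1 of 2-methylnaphthalene).

**Step 5**
Reactants: 8 1-bromo-4,5-dimethoxy-2-methylnaphthalene; 9 3-methoxy-4-(4,4,5,5-tetramethyl-1,3,2-dioxaborolan-2-yl)phenol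
Product: 10 4-(4,5-dimethoxy-2-methylnaphthalen-1-yl)-3-methoxyphenol
Conditions: Pd(OAc)2 (cat.), SPhos (2-dicyclohexylphosphino-2',6'-dimethoxybiphenyl, cat.), K3PO4, toluene/H2O (10:1), 90 °C
Reagents that add atoms: none
Why: Suzuki–Miyaura coupling with the more hindered partner as the bromide and the less hindered one as the boronate, a polarity and ligand system suited to biaryls with three ortho substituents and tolerant of a free phenol.

**Step 6**
Reactants: 10 4-(4,5-dimethoxy-2-methylnaphthalen-1-yl)-3-methoxyphenol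
Product: 11 4-(4,5-dimethoxy-2-methylnaphthalen-1-yl)-3-methoxyphenyl propan-2-ylcarbamate
Conditions: i-PrNCO, Et3N (cat.), CH2Cl2, rt
Reagents that add atoms: isopropyl isocyanate, CC(C)N=C=O
Why: Amine-catalysed addition of the phenol to the isocyanate (carbamoylation) installs an N-monoalkyl carbamate that directs ortho-metalation and is later removed under mild base.

**Step 7**
Reactants: 11 4-(4,5-dimethoxy-2-methylnaphthalen-1-yl)-3-methoxyphenyl propan-2-ylcarbamate
Product: 15 4-(4,5-dimethoxy-2-methylnaphthalen-1-yl)-3-methoxy-2-(trimethylsilyl)phenyl propan-2-ylcarbamate, via N-silyl carbamate 12 (not isolated), via aryllithium 13 (not isolated), via N-silyl C-silyl carbamate 14 (not isolated)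
Conditions: TBSOTf, TMEDA, Et2O, 0 °C to rt; n-BuLi (2.2 equiv), TMEDA, −78 °C; TMSCl, −78 °C to rt; aq. NaHSO4 work-up
Reagents that add atoms: chlorotrimethylsilane, C[Si](C)(C)Cl
Why: Directed ortho-metalation of the carbamate, N-silylated in the flask, in which the carbamate and the C3 methoxy group act together on H2 between the two oxygens (as in simpler 3-alkoxyphenyl carbamates), the aryllithium is trapped by TMSCl at −78 °C before any carbamoyl shift, and work-up removes the N-silyl group.

**Step 8**
Reactants: 15 4-(4,5-dimethoxy-2-methylnaphthalen-1-yl)-3-methoxy-2-(trimethylsilyl)phenyl propan-2-ylcarbamate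
Product: 17 4-(4,5-dimethoxy-2-methylnaphthalen-1-yl)-3-methoxy-2-(trimethylsilyl)phenyl trifluoromethanesulfonate, via silylphenol 16 (not isolated)
Conditions: DBU, Et2NH, MeCN, 40 °C; then PhNTf2, rt
Reagents that add atoms: N-phenylbis(trifluoromethanesulfonimide), O=S(=O)(N(c1ccccc1)S(=O)(=O)C(F)(F)F)C(F)(F)F
Why: E1cB cleavage of the N–H carbamate by DBU (the isocyanate is trapped by Et2NH as a urea) and triflation of the phenoxide with PhNTf2 in the same flask, the usual one-pot route to 2-silylaryl triflates, which avoids isolating the protodesilylation-prone silylphenol.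

**Step 9**
Reactants: 17 4-(4,5-dimethoxy-2-methylnaphthalen-1-yl)-3-methoxy-2-(trimethylsilyl)phenyl trifluoromethanesulfonate; 18 acetylacetone; 19 ammonia
Product: 22 7-(4,5-dimethoxy-2-methylnaphthalen-1-yl)-8-methoxy-1,3-dimethylisoquinoline, via aryne 20 (not isolated), via 1,5-diketone 21 (not isolated)
Conditions: CsF (3 equiv), 18 (1.5 equiv), MeCN, 80 °C; then 28% aq. NH3 (19), 60 °C, sealed tube
Reagents that add atoms: none
Why: Fluoride removes the trimethylsilyl group of 17 and triflate departs to give aryne 20 (C4a≡C8a), to which the cesium enolate of 18 adds through its central carbon at C4a, the terminus remote from the C8 methoxy group, because the inductive pull of that oxygen and the ring distortion it causes favour the carbanion at C8a. This anion adds to a neighbouring acetyl carbonyl (4-exo-trig) and the benzocyclobutenoxide opens to the 1,5-diketone 21, with an acetyl group on C8a and the acetonyl chain on C4a, a net insertion of the aryne into the C–C(=O) bond. The closest known reactions are the fluoride-induced acyl-alkylation of arynes by beta-ketoesters and 1,3-diketones, its one-pot extension with aqueous ammonia to 3-hydroxyisoquinolines, and the classical condensation of 2-acylaryl acetones with ammonia. Ammonia then condenses with the unhindered ketone and the nitrogen closes the pyridine ring by 6-exo-trig attack on the aryl ketone, two dehydrations giving the aromatic ring; no stereocentre is formed. The step needs regioselective aryne addition, which the C8 methoxy group secures (the C7 naphthyl group is not adjacent to the triple bond and does not oppose it), and it needs ammonia to be withheld until 17 is consumed, since ammonia itself adds to arynes and the diketone can close by aldol reaction if left under base.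

**Compound list**
1 | N,N-diethyl-2-methoxybenzamide | CCN(CC)C(=O)c1ccccc1OC | starting material
2 | 3-bromo-2-methylprop-1-ene | C=C(C)CBr | starting material
3 | [2-(diethylcarbamoyl)-3-methoxyphenyl]lithium | CCN(CC)C(=O)c1c([Li])cccc1OC | intermediate
4 | [2-(diethylcarbamoyl)-3-methoxyphenyl]magnesium bromide | CCN(CC)C(=O)c1c([Mg]Br)cccc1OC | intermediate
5 | N,N-diethyl-2-methoxy-6-(2-methylprop-2-en-1-yl)benzamide | CCN(CC)C(=O)c1c(CC(C)=C)cccc1OC | intermediate
6 | 8-methoxy-3-methylnaphthalen-1-ol | COc1cccc2cc(C)cc(O)c12 | intermediate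
7 | 1,8-dimethoxy-3-methylnaphthalene | COc1cccc2cc(C)cc(OC)c12 | intermediate
8 | 1-bromo-4,5-dimethoxy-2-methylnaphthalene | COc1cc(C)c(Br)c2cccc(OC)c12 | intermediate
9 | 3-methoxy-4-(4,4,5,5-tetramethyl-1,3,2-dioxaborolan-2-yl)phenol | COc1cc(O)ccc1B1OC(C)(C)C(C)(C)O1 | starting material
10 | 4-(4,5-dimethoxy-2-methylnaphthalen-1-yl)-3-methoxyphenol | COc1cc(O)ccc1-c1c(C)cc(OC)c2c(OC)cccc12 | intermediate
11 | 4-(4,5-dimethoxy-2-methylnaphthalen-1-yl)-3-methoxyphenyl propan-2-ylcarbamate | COc1cc(OC(=O)NC(C)C)ccc1-c1c(C)cc(OC)c2c(OC)cccc12 | intermediate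
12 | 4-(4,5-dimethoxy-2-methylnaphthalen-1-yl)-3-methoxyphenyl N-(tert-butyldimethylsilyl)-N-(propan-2-yl)carbamate | COc1cc(OC(=O)N(C(C)C)[Si](C)(C)C(C)(C)C)ccc1-c1c(C)cc(OC)c2c(OC)cccc12 | intermediate
13 | 2-lithio derivative of 12 (lithium between the carbamate and methoxy oxygens) | COc1c([Li])c(OC(=O)N(C(C)C)[Si](C)(C)C(C)(C)C)ccc1-c1c(C)cc(OC)c2c(OC)cccc12 | intermediate
14 | 4-(4,5-dimethoxy-2-methylnaphthalen-1-yl)-3-methoxy-2-(trimethylsilyl)phenyl N-(tert-butyldimethylsilyl)-N-(propan-2-yl)carbamate | COc1c([Si](C)(C)C)c(OC(=O)N(C(C)C)[Si](C)(C)C(C)(C)C)ccc1-c1c(C)cc(OC)c2c(OC)cccc12 | intermediate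
15 | 4-(4,5-dimethoxy-2-methylnaphthalen-1-yl)-3-methoxy-2-(trimethylsilyl)phenyl propan-2-ylcarbamate | COc1c([Si](C)(C)C)c(OC(=O)NC(C)C)ccc1-c1c(C)cc(OC)c2c(OC)cccc12 | intermediate
16 | 4-(4,5-dimethoxy-2-methylnaphthalen-1-yl)-3-methoxy-2-(trimethylsilyl)phenol | COc1c([Si](C)(C)C)c(O)ccc1-c1c(C)cc(OC)c2c(OC)cccc12 | intermediate
17 | 4-(4,5-dimethoxy-2-methylnaphthalen-1-yl)-3-methoxy-2-(trimethylsilyl)phenyl trifluoromethanesulfonate | COc1c(-c2c(C)cc(OC)c3c(OC)cccc23)ccc(OS(=O)(=O)C(F)(F)F)c1[Si](C)(C)C | intermediate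
18 | acetylacetone (pentane-2,4-dione) | CC(=O)CC(C)=O | starting material
19 | ammonia | N | starting material
20 | 4-(4,5-dimethoxy-2-methylnaphthalen-1-yl)-3-methoxybenzyne (triple bond between C1 and C2 of the benzene ring) | COC1=C(c2c(C)cc(OC)c3c(OC)cccc23)C=CC#C1 | intermediate
21 | 1-[2-acetyl-4-(4,5-dimethoxy-2-methylnaphthalen-1-yl)-3-methoxyphenyl]propan-2-one | COc1c(-c2c(C)cc(OC)c3c(OC)cccc23)ccc(CC(C)=O)c1C(C)=O | intermediate
22 | 7-(4,5-dimethoxy-2-methylnaphthalen-1-yl)-8-methoxy-1,3-dimethylisoquinoline | COc1c(-c2c(C)cc(OC)c3c(OC)cccc23)ccc2cc(C)nc(C)c12 | target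

**Count**
Total steps: 9. Longest linear sequence: 9 steps (1 to 22).

**Steps most likely to fail**

Step 9. The diketone 21 may close by intramolecular aldol condensation to a naphthol under the basic fluoride conditions before ammonia is added, or the diketone enolate may insert less efficiently than a ketoester enolate. The fallback sets out from silyl triflate 17 and uses the ketoester variant. CsF and methyl acetoacetate in MeCN at 80 °C should give, through the same aryne 20, methyl 2-[2-acetyl-4-(4,5-dimethoxy-2-methylnaphthalen-1-yl)-3-methoxyphenyl]acetate F1. Aqueous ammonia added to the same flask should close it to 7-(4,5-dimethoxy-2-methylnaphthalen-1-yl)-8-methoxy-1-methylisoquinolin-3-ol F2. Triflation (Tf2O, pyridine, CH2Cl2, 0 °C) should give 7-(4,5-dimethoxy-2-methylnaphthalen-1-yl)-8-methoxy-1-methylisoquinolin-3-yl trifluoromethanesulfonate F3. Cross-coupling with trimethylboroxine (Pd(PPh3)4, K2CO3, 1,4-dioxane, 100 °C) then installs the C3 methyl group and comes back to the route at target 22.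

Step 7. Metalation may occur at the other ortho position of the carbamate (C6), because the methoxy group is twisted by the neighbouring naphthyl group and directs less well; carbamoyl migration on warming is a second failure path. The fallback sets out from bromide 8 and moves the hydroxyl group so that only one ortho position is open.
- Bromine–lithium exchange (n-BuLi, THF, −78 °C) gives (4,5-dimethoxy-2-methylnaphthalen-1-yl)lithium F4. Quenching with 2-isopropoxy-4,4,5,5-tetramethyl-1,3,2-dioxaborolane gives 2-(4,5-dimethoxy-2-methylnaphthalen-1-yl)-4,4,5,5-tetramethyl-1,3,2-dioxaborolane F5.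
- Suzuki–Miyaura coupling with purchased 3-bromo-2-methoxyphenol (Pd(OAc)2, SPhos, K3PO4) gives 3-(4,5-dimethoxy-2-methylnaphthalen-1-yl)-2-methoxyphenol F6.
- Isopropyl isocyanate gives 3-(4,5-dimethoxy-2-methylnaphthalen-1-yl)-2-methoxyphenyl propan-2-ylcarbamate F7.
- Under the conditions of step 7 this passes through its N-(tert-butyldimethylsilyl) derivative F8, the 6-lithio derivative of that compound F9 and the N-(tert-butyldimethylsilyl) 6-(trimethylsilyl) carbamate F10. Work-up gives 3-(4,5-dimethoxy-2-methylnaphthalen-1-yl)-2-methoxy-6-(trimethylsilyl)phenyl propan-2-ylcarbamate F11.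
- Under the conditions of step 8, cleavage to 3-(4,5-dimethoxy-2-methylnaphthalen-1-yl)-2-methoxy-6-(trimethylsilyl)phenol F12 and triflation give 3-(4,5-dimethoxy-2-methylnaphthalen-1-yl)-2-methoxy-6-(trimethylsilyl)phenyl trifluoromethanesulfonate F13.
- This isomeric precursor carries the silyl and triflate groups on the same two ring carbons in exchanged positions. With CsF it releases the same aryne, so the fallback comes back to the route at aryne 20 in step 9.

Step 4. Bromination may occur at the other alpha position para to a methoxy group (C5 of 7), or go on to a dibromide, and a wrong isomer would be carried through the route unnoticed. The fallback sets out from naphthol 6. Bromination of the free naphthol (NBS, MeCN, −20 °C) is directed para by the hydroxyl group, a stronger director than the methoxy group of the other ring, and should give 4-bromo-8-methoxy-3-methylnaphthalen-1-ol F14. O-Methylation (MeI, K2CO3, DMF) then comes back to the route at bromide 8.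

**Further compounds**
F1 | step 9 | methyl 2-[2-acetyl-4-(4,5-dimethoxy-2-methylnaphthalen-1-yl)-3-methoxyphenyl]acetate | COC(=O)Cc1ccc(-c2c(C)cc(OC)c3c(OC)cccc23)c(OC)c1C(C)=O
F2 | step 9 | 7-(4,5-dimethoxy-2-methylnaphthalen-1-yl)-8-methoxy-1-methylisoquinolin-3-ol | COc1c(-c2c(C)cc(OC)c3c(OC)cccc23)ccc2cc(O)nc(C)c12
F3 | step 9 | 7-(4,5-dimethoxy-2-methylnaphthalen-1-yl)-8-methoxy-1-methylisoquinolin-3-yl trifluoromethanesulfonate | COc1c(-c2c(C)cc(OC)c3c(OC)cccc23)ccc2cc(OS(=O)(=O)C(F)(F)F)nc(C)c12
F4 | step 7 | (4,5-dimethoxy-2-methylnaphthalen-1-yl)lithium | COc1cc(C)c([Li])c2cccc(OC)c12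
F5 | step 7 | 2-(4,5-dimethoxy-2-methylnaphthalen-1-yl)-4,4,5,5-tetramethyl-1,3,2-dioxaborolane | COc1cc(C)c(B3OC(C)(C)C(C)(C)O3)c2cccc(OC)c12
F6 | step 7 | 3-(4,5-dimethoxy-2-methylnaphthalen-1-yl)-2-methoxyphenol | COc1c(O)cccc1-c1c(C)cc(OC)c2c(OC)cccc12
F7 | step 7 | 3-(4,5-dimethoxy-2-methylnaphthalen-1-yl)-2-methoxyphenyl propan-2-ylcarbamate | COc1c(OC(=O)NC(C)C)cccc1-c1c(C)cc(OC)c2c(OC)cccc12
F8 | step 7 | 3-(4,5-dimethoxy-2-methylnaphthalen-1-yl)-2-methoxyphenyl N-(tert-butyldimethylsilyl)-N-(propan-2-yl)carbamate | COc1c(OC(=O)N(C(C)C)[Si](C)(C)C(C)(C)C)cccc1-c1c(C)cc(OC)c2c(OC)cccc12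
F9 | step 7 | 6-lithio derivative of F8 | COc1c(OC(=O)N(C(C)C)[Si](C)(C)C(C)(C)C)c([Li])ccc1-c1c(C)cc(OC)c2c(OC)cccc12
F10 | step 7 | 3-(4,5-dimethoxy-2-methylnaphthalen-1-yl)-2-methoxy-6-(trimethylsilyl)phenyl N-(tert-butyldimethylsilyl)-N-(propan-2-yl)carbamate | COc1c(OC(=O)N(C(C)C)[Si](C)(C)C(C)(C)C)c([Si](C)(C)C)ccc1-c1c(C)cc(OC)c2c(OC)cccc12
F11 | step 7 | 3-(4,5-dimethoxy-2-methylnaphthalen-1-yl)-2-methoxy-6-(trimethylsilyl)phenyl propan-2-ylcarbamate | COc1c(OC(=O)NC(C)C)c([Si](C)(C)C)ccc1-c1c(C)cc(OC)c2c(OC)cccc12
F12 | step 7 | 3-(4,5-dimethoxy-2-methylnaphthalen-1-yl)-2-methoxy-6-(trimethylsilyl)phenol | COc1c(O)c([Si](C)(C)C)ccc1-c1c(C)cc(OC)c2c(OC)cccc12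
F13 | step 7 | 3-(4,5-dimethoxy-2-methylnaphthalen-1-yl)-2-methoxy-6-(trimethylsilyl)phenyl trifluoromethanesulfonate | COc1c(OS(=O)(=O)C(F)(F)F)c([Si](C)(C)C)ccc1-c1c(C)cc(OC)c2c(OC)cccc12
F14 | step 4 | 4-bromo-8-methoxy-3-methylnaphthalen-1-ol | COc1cccc2c(Br)c(C)cc(O)c12
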